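**Strategy.** The spiro cyclohexene ring is a 2-methylcyclohex-2-en-1-ol, so it is opened at the C7–C8 bond between the carbinol carbon and the methyl-bearing alkene carbon. An intramolecular Nozaki–Hiyama–Kishi reaction of a (Z)-alkenyl iodide arm with an acetaldehyde arm, both on the quaternary cyclopentane carbon C5, closes this ring and sets the C7 alcohol in one operation. The precursor cyclopentane takes its four stereocentres from (S)-pulegone and from a temporary cyclohexanone ring (Robinson annulation, hydroxyl-directed hydrogenation). Ozonolysis then cuts that ring open to release the two side arms. The ylidene butenolide is built last on a terminal alkyne.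

Key step: step 16

Remark: the target is read as (1R,4S,5S,7S) in spiro[4.5]decene numbering with an (S) side-chain carbon and a (Z)-ylidene butenolide; (S)-(−)-pulegone is taken as the commercial source of the C4 methyl stereocentre.

**Step 1**
Reactants: 1 (S)-(−)-pulegone
Product: 3 methyl (2S)-2-methyl-5-(propan-2-ylidene)cyclopentane-1-carboxylate (methyl pulegenate; C1 epimers), via pulegone dibromide 2 (not isolated)
Conditions: Br2, NaHCO3, Et2O, 0 °C; then NaOMe, MeOH, reflux
Reagents that add atoms: sodium methoxide, C[O-].[Na+]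
Why: Favorskii ring contraction of the dibromo ketone (cyclopropanone, methoxide opening, loss of the second bromide) should give the cyclopentane ester and leave the remote methyl stereocentre untouched.

**Step 2**
Reactants: 3 methyl pulegenate
Product: 4 methyl (1R,2S)-2-methyl-5-oxocyclopentane-1-carboxylate
Conditions: O3, CH2Cl2/MeOH, −78 °C; then Me2S
Reagents that add atoms: ozone, [O-][O+]=O
Why: Ozonolysis of the tetrasubstituted exocyclic alkene should give the β-keto ester, whose C1 centre settles trans to the methyl group by enolisation.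

**Step 3**
Reactants: 4 methyl (1R,2S)-2-methyl-5-oxocyclopentane-1-carboxylate; 5 ethyl vinyl ketone
Product: 7 methyl (1S,7aS)-1,4-dimethyl-5-oxo-2,3,5,6,7,7a-hexahydro-1H-indene-7a-carboxylate, via Michael adduct 6 (not isolated)
Conditions: Et3N (5 mol%), toluene, rt; then p-TsOH·H2O (20 mol%), reflux, Dean–Stark
Reagents that add atoms: none
Why: Robinson annulation; the Michael addition of the β-keto ester enol should occur on the face opposite the adjacent methyl group and so set the quaternary centre C7a, and the acid-mediated aldol condensation then closes the temporary cyclohexenone.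

**Step 4**
Reactants: 7 the bicyclic enone
Product: 8 methyl (1S,5S,7aS)-5-hydroxy-1,4-dimethyl-2,3,5,6,7,7a-hexahydro-1H-indene-7a-carboxylate
Conditions: NaBH4, CeCl3·7H2O, MeOH, −78 to 0 °C
Reagents that add atoms: none
Why: Luche 1,2-reduction; axial hydride attack anti to the pseudoaxial angular ester should place the C5 hydroxyl on the ester face.

**Step 5**
Reactants: 8 the allylic alcohol
Product: 9 methyl (1S,3aR,4S,5S,7aS)-5-hydroxy-1,4-dimethyloctahydro-1H-indene-7a-carboxylate
Conditions: H2 (1 atm), [Ir(cod)(PCy3)(py)]PF6 (10 mol%), CH2Cl2, rt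
Reagents that add atoms: none
Why: Hydroxyl-directed homogeneous hydrogenation of the tetrasubstituted alkene; the allylic hydroxyl and the ester carbonyl bind iridium on the same face, so syn delivery of H2 should give the cis ring fusion (C3a) and the C4 methyl trans to the ester.

**Step 6**
Reactants: 9 the saturated alcohol
Product: 10 methyl (1S,3aR,4S,7aS)-1,4-dimethyl-5-oxooctahydro-1H-indene-7a-carboxylate
Conditions: Dess–Martin periodinane, NaHCO3, CH2Cl2, 0 °C to rt
Reagents that add atoms: none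
Why: Dess–Martin oxidation under buffered, non-enolising conditions should return the ketone without epimerising C4.

**Step 7**
Reactants: 10 the cis-fused ketone
Product: 11 methyl (1S,3aR,4S,7aS)-1,4-dimethyl-5-[(trimethylsilyl)oxy]-2,3,3a,4,7,7a-hexahydro-1H-indene-7a-carboxylate
Conditions: LiN(iPr)2, Me3SiCl (in situ quench), THF, −78 °C
Reagents that add atoms: chlorotrimethylsilane, C[Si](C)(C)Cl
Why: Kinetic enolisation removes a proton from the unhindered C6 methylene and not from the C4 methine, so silylation should give the C5=C6 silyl enol ether and keep C4 intact.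

**Step 8**
Reactants: 11 the silyl enol ether
Product: 13 (2S)-2-[(1R,2S,3S)-2-(methoxycarbonyl)-3-methyl-2-(2-oxoethyl)cyclopentyl]propanoic acid, via silyl ester aldehyde 12 (not isolated)
Conditions: O3, CH2Cl2, −78 °C; Me2S; aqueous work-up
Reagents that add atoms: ozone, [O-][O+]=O
Why: Ozonolysis of the silyl enol ether cleaves the C5–C6 bond of the temporary ring and should release the acetaldehyde arm on the quaternary carbon and the propanoic acid on the neighbouring carbon in differentiated oxidation states.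

**Step 9**
Reactants: 13 the aldehyde acid
Product: 14 (2S)-2-[(1R,2S,3S)-2-[(2Z)-3-iodobut-2-en-1-yl]-2-(methoxycarbonyl)-3-methylcyclopentyl]propanoic acid
Conditions: EtPPh3I, n-BuLi, THF; I2, −78 °C; NaN(SiMe3)2, −78 °C; then 13 (as its sodium salt), −78 to −20 °C
Reagents that add atoms: ethyltriphenylphosphonium iodide, CC[P+](c1ccccc1)(c1ccccc1)c1ccccc1.[I-]; iodine, II
Why: Stork–Zhao variant of the Wittig reaction; the α-iodo ylide should give the (Z)-2-iodoalkene through the kinetically favoured cis-oxaphosphetane, and the carboxylate is inert.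

**Step 10**
Reactants: 14 the iodoalkenyl acid
Product: 15 methyl (1S,2S,5R)-5-[(2S)-1-hydroxypropan-2-yl]-1-[(2Z)-3-iodobut-2-en-1-yl]-2-methylcyclopentane-1-carboxylate
Conditions: BH3·SMe2, THF, 0 °C to rt; MeOH, aqueous work-up
Reagents that add atoms: none
Why: Borane reduces the carboxylic acid through its acyloxyborane much faster than the hindered methyl ester or the iodoalkene, so the two carboxyl groups should be told apart.

**Step 11**
Reactants: 15 the primary alcohol
Product: 16 methyl (1S,2S,5R)-1-[(2Z)-3-iodobut-2-en-1-yl]-2-methyl-5-[(2S)-1-oxopropan-2-yl]cyclopentane-1-carboxylate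
Conditions: Dess–Martin periodinane, NaHCO3, CH2Cl2, 0 °C
Reagents that add atoms: none
Why: Buffered Dess–Martin oxidation should give the α-branched aldehyde without epimerisation; it is used at once.

**Step 12**
Reactants: 16 the aldehyde
Product: 17 methyl (1S,2S,5R)-5-[(2S)-but-3-yn-2-yl]-1-[(2Z)-3-iodobut-2-en-1-yl]-2-methylcyclopentane-1-carboxylate
Conditions: dimethyl (1-diazo-2-oxopropyl)phosphonate, K2CO3, MeOH, 0 °C to rt
Reagents that add atoms: dimethyl (1-diazo-2-oxopropyl)phosphonate, CC(=O)C(=[N+]=[N-])P(=O)(OC)OC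
Why: Seyferth–Gilbert homologation with the Ohira–Bestmann reagent should convert the aldehyde into the terminal alkyne under carbonate conditions mild enough to keep the adjacent stereocentre.

**Step 13**
Reactants: 17 the alkyne ester
Product: 18 (1S,2S,5R)-5-[(2S)-but-3-yn-2-yl]-1-[(2Z)-3-iodobut-2-en-1-yl]-2-methylcyclopentane-1-carbaldehyde
Conditions: iBu2AlH (1.2 equiv), CH2Cl2, −78 °C; aq. potassium sodium tartrate
Reagents that add atoms: none
Why: Partial reduction of the neopentyl-type ester should stop at the aldehyde because the hindered aluminium hemiacetal survives at −78 °C until work-up.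

**Step 14**
Reactants: 18 the quaternary aldehyde
Product: 19 (1S,2S,3R)-3-[(2S)-but-3-yn-2-yl]-2-[(2Z)-3-iodobut-2-en-1-yl]-2-(2-methoxyethenyl)-1-methylcyclopentane (E/Z mixture at the enol ether)
Conditions: Ph3P(Cl)CH2OMe, NaN(SiMe3)2 (excess), THF, 0 °C to rt
Reagents that add atoms: (methoxymethyl)triphenylphosphonium chloride, COC[P+](c1ccccc1)(c1ccccc1)c1ccccc1.[Cl-]
Why: Wittig methoxymethylenation adds the one carbon that will become the carbinol carbon C7; the aldehyde has no α-hydrogen, so it cannot enolise.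

**Step 15**
Reactants: 19 the enol ether
Product: 20 2-[(1S,2S,5R)-5-[(2S)-but-3-yn-2-yl]-1-[(2Z)-3-iodobut-2-en-1-yl]-2-methylcyclopentyl]acetaldehyde
Conditions: 2 M HCl, THF, rt
Reagents that add atoms: water, O
Why: Acid hydrolysis of the enol ether should unmask the homologated aldehyde while the alkyne and the iodoalkene are inert.

**Step 16**
Reactants: 20 the iodoalkenyl aldehyde
Product: 22 (1R,4S,5S,7S)-1-[(2S)-but-3-yn-2-yl]-4,8-dimethylspiro[4.5]dec-8-en-7-ol, via alkenylchromium species 21 (not isolated)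
Conditions: CrCl2 (8 equiv), NiCl2 (2 mol%), degassed DMSO, rt, 0.005 M, slow addition of 20
Reagents that add atoms: none
Why: NiCl2 is reduced by CrCl2 to zerovalent nickel, which inserts into the C–I bond; transmetalation to trivalent chromium gives alkenylchromium 21 with retention of the Z geometry, and this adds 1,2 to the aldehyde (intramolecular Nozaki–Hiyama–Kishi reaction, closest known type the alkenyl iodide–aldehyde cyclisation to 2-substituted cyclohex-2-enols). The six-membered ring closes in a 6-exo-trig mode at the C=O group, with the Z alkene ending inside the ring as C8=C9 and the new bond joining C7 to C8. The new stereocentre C7 is controlled by the spiro carbon C5: in the half-chair transition state the forming C–O bond should be pseudoaxial to avoid A(1,2) strain with the C8 methyl group and the chromium. C1, which turns only its hydrogen toward C6 and C7, then takes the axial site on C5, whereas C4 would push its methyl group into the ring, so the oxygen ends syn to C1 and the 7S alcohol is expected. The step needs chemoselectivity for the aldehyde over the terminal alkyne, which organochromium reagents neither deprotonate nor add to. It also needs ring closure over oligomerisation, secured by high dilution and slow addition, and the Z geometry from step 9 is what allows closure.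

**Step 17**
Reactants: 23 propargyl alcohol
Product: 25 (2Z)-3-iodo-2-methylprop-2-en-1-ol, via alkenylmagnesium alkoxide 24 (not isolated)
Conditions: MeMgBr (3 equiv), CuI (10 mol%), Et2O/THF, −10 °C to rt; then I2, −78 to 0 °C
Reagents that add atoms: methylmagnesium bromide, C[Mg]Br; iodine, II
Why: Copper-catalysed anti-carbomagnesiation of the propargylic alkoxide gives a chelated alkenylmagnesium whose iodinolysis with retention should place iodine cis to the hydroxymethyl group.

**Step 18**
Reactants: 25 the iodo allylic alcohol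
Product: 26 (2Z)-3-iodo-2-methylprop-2-enoic acid
Conditions: CrO3, H2SO4, acetone/H2O, 0 °C
Reagents that add atoms: water, O
Why: Jones oxidation takes the primary allylic alcohol to the acid through the aldehyde hydrate without touching the alkene geometry.

**Step 19**
Reactants: 22 the spirocyclic alkynol; 26 (2Z)-3-iodo-2-methylprop-2-enoic acid
Product: 28 (5Z)-5-{(2S)-2-[(1R,4S,5S,7S)-7-hydroxy-4,8-dimethylspiro[4.5]dec-8-en-1-yl]propylidene}-3-methylfuran-2(5H)-one, via enynoic acid 27 (not isolated)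
Conditions: Pd(PPh3)4 (5 mol%), CuI (10 mol%), Et3N (3 equiv), MeCN, rt
Reagents that add atoms: none
Why: Sonogashira coupling gives the (Z)-enynoic acid, whose carboxylate adds anti across the metal-activated alkyne in a 5-exo-dig lactonisation, which should give the (Z)-ylidene butenolide; the free allylic alcohol is kept at this stage so that no allylic ester is exposed to zerovalent palladium.

**Step 20**
Reactants: 28 the butenolide alcohol; 29 3-phenylpropanoyl chloride
Product: 30 (1R,4S,5S,7S)-4,8-dimethyl-1-{(2S)-1-[(2Z)-4-methyl-5-oxofuran-2(5H)-ylidene]propan-2-yl}spiro[4.5]dec-8-en-7-yl 3-phenylpropanoate (CNP0260277.1)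
Conditions: pyridine, DMAP (cat.), CH2Cl2, 0 °C to rt
Reagents that add atoms: none
Why: Nucleophilic-catalysed acylation of the secondary allylic alcohol proceeds with retention at C7 and should leave the ylidene butenolide untouched.

**Compound list**

1 | (S)-(−)-pulegone, (5S)-5-methyl-2-(propan-2-ylidene)cyclohexan-1-one | C[C@H]1CCC(=C(C)C)C(=O)C1 | starting material
2 | pulegone dibromide, (5S)-2-bromo-2-(2-bromopropan-2-yl)-5-methylcyclohexan-1-one (C2 epimers) | C[C@H]1CCC(Br)(C(C)(C)Br)C(=O)C1 | intermediate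
3 | methyl (2S)-2-methyl-5-(propan-2-ylidene)cyclopentane-1-carboxylate (C1 epimers) | CC(C)=C1CC[C@H](C)C1C(=O)OC | intermediate
4 | methyl (1R,2S)-2-methyl-5-oxocyclopentane-1-carboxylate | O=C1CC[C@H](C)[C@H]1C(=O)OC | intermediate
5 | ethyl vinyl ketone (pent-1-en-3-one) | CCC(=O)C=C | starting material
6 | methyl (1S,2S)-2-methyl-5-oxo-1-(3-oxopentyl)cyclopentane-1-carboxylate | O=C1CC[C@H](C)[C@@]1(C(=O)OC)CCC(=O)CC | intermediate
7 | methyl (1S,7aS)-1,4-dimethyl-5-oxo-2,3,5,6,7,7a-hexahydro-1H-indene-7a-carboxylate | CC1=C2CC[C@H](C)[C@@]2(C(=O)OC)CCC1=O | intermediate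
8 | methyl (1S,5S,7aS)-5-hydroxy-1,4-dimethyl-2,3,5,6,7,7a-hexahydro-1H-indene-7a-carboxylate | CC1=C2CC[C@H](C)[C@@]2(C(=O)OC)CC[C@@H]1O | intermediate
9 | methyl (1S,3aR,4S,5S,7aS)-5-hydroxy-1,4-dimethyloctahydro-1H-indene-7a-carboxylate | O[C@@H]1[C@@H](C)[C@H]2CC[C@H](C)[C@@]2(C(=O)OC)CC1 | intermediate
10 | methyl (1S,3aR,4S,7aS)-1,4-dimethyl-5-oxooctahydro-1H-indene-7a-carboxylate | O=C1[C@@H](C)[C@H]2CC[C@H](C)[C@@]2(C(=O)OC)CC1 | intermediate
11 | methyl (1S,3aR,4S,7aS)-1,4-dimethyl-5-[(trimethylsilyl)oxy]-2,3,3a,4,7,7a-hexahydro-1H-indene-7a-carboxylate | C[Si](C)(C)OC1=CC[C@]2(C(=O)OC)[C@@H](C)CC[C@@H]2[C@@H]1C | intermediate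
12 | trimethylsilyl (2S)-2-[(1R,2S,3S)-2-(methoxycarbonyl)-3-methyl-2-(2-oxoethyl)cyclopentyl]propanoate | C[Si](C)(C)OC(=O)[C@@H](C)[C@H]1CC[C@H](C)[C@@]1(C(=O)OC)CC=O | intermediate
13 | (2S)-2-[(1R,2S,3S)-2-(methoxycarbonyl)-3-methyl-2-(2-oxoethyl)cyclopentyl]propanoic acid | OC(=O)[C@@H](C)[C@H]1CC[C@H](C)[C@@]1(C(=O)OC)CC=O | intermediate
14 | (2S)-2-[(1R,2S,3S)-2-[(2Z)-3-iodobut-2-en-1-yl]-2-(methoxycarbonyl)-3-methylcyclopentyl]propanoic acid | OC(=O)[C@@H](C)[C@H]1CC[C@H](C)[C@@]1(C(=O)OC)C/C=C(/C)I | intermediate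
15 | methyl (1S,2S,5R)-5-[(2S)-1-hydroxypropan-2-yl]-1-[(2Z)-3-iodobut-2-en-1-yl]-2-methylcyclopentane-1-carboxylate | OC[C@@H](C)[C@H]1CC[C@H](C)[C@@]1(C(=O)OC)C/C=C(/C)I | intermediate
16 | methyl (1S,2S,5R)-1-[(2Z)-3-iodobut-2-en-1-yl]-2-methyl-5-[(2S)-1-oxopropan-2-yl]cyclopentane-1-carboxylate | O=C[C@@H](C)[C@H]1CC[C@H](C)[C@@]1(C(=O)OC)C/C=C(/C)I | intermediate
17 | methyl (1S,2S,5R)-5-[(2S)-but-3-yn-2-yl]-1-[(2Z)-3-iodobut-2-en-1-yl]-2-methylcyclopentane-1-carboxylate | C#C[C@@H](C)[C@H]1CC[C@H](C)[C@@]1(C(=O)OC)C/C=C(/C)I | intermediate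
18 | (1S,2S,5R)-5-[(2S)-but-3-yn-2-yl]-1-[(2Z)-3-iodobut-2-en-1-yl]-2-methylcyclopentane-1-carbaldehyde | C#C[C@@H](C)[C@H]1CC[C@H](C)[C@@]1(C=O)C/C=C(/C)I | intermediate
19 | (1S,2S,3R)-3-[(2S)-but-3-yn-2-yl]-2-[(2Z)-3-iodobut-2-en-1-yl]-2-(2-methoxyethenyl)-1-methylcyclopentane (E/Z at the enol ether) | C#C[C@@H](C)[C@H]1CC[C@H](C)[C@@]1(C=COC)C/C=C(/C)I | intermediate
20 | 2-[(1S,2S,5R)-5-[(2S)-but-3-yn-2-yl]-1-[(2Z)-3-iodobut-2-en-1-yl]-2-methylcyclopentyl]acetaldehyde | C#C[C@@H](C)[C@H]1CC[C@H](C)[C@@]1(CC=O)C/C=C(/C)I | intermediate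
21 | [(2Z)-4-{(1S,2S,5R)-5-[(2S)-but-3-yn-2-yl]-2-methyl-1-(2-oxoethyl)cyclopentyl}but-2-en-2-yl]chromium dichloride (trivalent chromium) | C#C[C@@H](C)[C@H]1CC[C@H](C)[C@@]1(CC=O)C/C=C(/C)[Cr](Cl)Cl | intermediate
22 | (1R,4S,5S,7S)-1-[(2S)-but-3-yn-2-yl]-4,8-dimethylspiro[4.5]dec-8-en-7-ol | C#C[C@@H](C)[C@H]1CC[C@H](C)[C@@]12CC=C(C)[C@@H](O)C2 | intermediate
23 | propargyl alcohol (prop-2-yn-1-ol) | C#CCO | starting material
24 | bromomagnesium (2Z)-3-(bromomagnesio)-2-methylprop-2-en-1-olate | C/C(=C/[Mg]Br)CO[Mg]Br | intermediate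
25 | (2Z)-3-iodo-2-methylprop-2-en-1-ol | C/C(=C/I)CO | intermediate
26 | (2Z)-3-iodo-2-methylprop-2-enoic acid | C/C(=C/I)C(=O)O | intermediate
27 | (2Z,6S)-6-[(1R,4S,5S,7S)-7-hydroxy-4,8-dimethylspiro[4.5]dec-8-en-1-yl]-2-methylhept-2-en-4-ynoic acid | C/C(=C/C#C[C@@H](C)[C@H]1CC[C@H](C)[C@@]12CC=C(C)[C@@H](O)C2)C(=O)O | intermediate
28 | (5Z)-5-{(2S)-2-[(1R,4S,5S,7S)-7-hydroxy-4,8-dimethylspiro[4.5]dec-8-en-1-yl]propylidene}-3-methylfuran-2(5H)-one | CC1=C/C(=C/[C@@H](C)[C@H]2CC[C@H](C)[C@@]23CC=C(C)[C@@H](O)C3)OC1=O | intermediate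
29 | 3-phenylpropanoyl chloride | O=C(Cl)CCc1ccccc1 | starting material
30 | (1R,4S,5S,7S)-4,8-dimethyl-1-{(2S)-1-[(2Z)-4-methyl-5-oxofuran-2(5H)-ylidene]propan-2-yl}spiro[4.5]dec-8-en-7-yl 3-phenylpropanoate | CC1=C/C(=C/[C@@H](C)[C@H]2CC[C@H](C)[C@@]23CC=C(C)[C@@H](OC(=O)CCc2ccccc2)C3)OC1=O | target

**Step count.** 20 steps in total. The longest linear sequence is 18 steps (steps 1–16, 19 and 20); steps 17 and 18 make the iodo acid 26 in a side branch.

**The three steps most likely to fail**

Step 16 (key step). Facial selectivity in the addition of the alkenylchromium to the aldehyde may be poor, so that C7 forms as a mixture or mainly as the unwanted epimer. The fallback sets out from 20: the cyclisation mixture of 22 and (1R,4S,5S,7R)-1-[(2S)-but-3-yn-2-yl]-4,8-dimethylspiro[4.5]dec-8-en-7-ol F1 is oxidised with Dess–Martin periodinane to the spiro enone (1R,4S,5S)-1-[(2S)-but-3-yn-2-yl]-4,8-dimethylspiro[4.5]dec-8-en-7-one F2. This is then reduced with (R)-2-methyl-CBS-oxazaborolidine and catecholborane in toluene at −78 °C (Corey–Bakshi–Shibata reduction). The alkenyl side of the ketone acts as the large group, so the reagent should deliver the 7S alcohol, and catecholborane leaves the alkyne alone at this temperature. The fallback comes back to the route at 22.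

Step 5. The hindered tetrasubstituted alkene may be reduced slowly or incompletely, the iridium catalyst may be deactivated, or hydrogen may be delivered from the wrong face if coordination does not dominate. The fallback sets out from 7 and relies on anchoring of an angular hydroxymethyl group to a heterogeneous catalyst instead. iBu2AlH (excess) reduces ketone and ester to the diol (1S,5S,7aS)-7a-(hydroxymethyl)-1,4-dimethyl-2,3,5,6,7,7a-hexahydro-1H-inden-5-ol F3. Hydrogenation over Pd/C in EtOH, in which both hydroxyl groups hold the lower face on the metal surface, should give the cis-fused (1S,3aR,4S,5S,7aS)-7a-(hydroxymethyl)-1,4-dimethyloctahydro-1H-inden-5-ol F4. Swern oxidation gives the keto aldehyde (1S,3aR,4S,7aS)-1,4-dimethyl-5-oxooctahydro-1H-indene-7a-carbaldehyde F5, and Pinnick oxidation gives the keto acid (1S,3aR,4S,7aS)-1,4-dimethyl-5-oxooctahydro-1H-indene-7a-carboxylic acid F6. Esterification with Me3SiCHN2 brings the material back to the route at 10.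

Step 9. The unstable iodo ylide may be quenched by the carboxylic acid, the carboxylate may be poorly soluble at −78 °C, and the Z selectivity may erode. The fallback sets out from 10 and avoids the acid by cleaving an alkene instead of an enol ether. Kinetic enolisation (LiN(iPr)2, PhNTf2) gives the enol triflate methyl (1S,3aR,4S,7aS)-1,4-dimethyl-5-{[(trifluoromethyl)sulfonyl]oxy}-2,3,3a,4,7,7a-hexahydro-1H-indene-7a-carboxylate F7. Pd(OAc)2/PPh3-catalysed formate reduction (HCO2H, Bu3N, DMF) gives the cyclohexene methyl (1S,3aR,4R,7aS)-1,4-dimethyl-2,3,3a,4,7,7a-hexahydro-1H-indene-7a-carboxylate F8 (same configuration as 10; the C4 descriptor changes by priority only). Ozonolysis (O3; Me2S) gives the dialdehyde methyl (1S,2S,5R)-2-methyl-1-(2-oxoethyl)-5-[(2S)-1-oxopropan-2-yl]cyclopentane-1-carboxylate F9. One equivalent of the iodo ylide at −78 °C should then take the unbranched acetaldehyde arm in preference to the α-branched aldehyde, which comes back to the route at 16 and skips steps 10 and 11.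

**Further compounds**

F1 | step 16 | (1R,4S,5S,7R)-1-[(2S)-but-3-yn-2-yl]-4,8-dimethylspiro[4.5]dec-8-en-7-ol | C#C[C@@H](C)[C@H]1CC[C@H](C)[C@@]12CC=C(C)[C@H](O)C2
F2 | step 16 | (1R,4S,5S)-1-[(2S)-but-3-yn-2-yl]-4,8-dimethylspiro[4.5]dec-8-en-7-one | C#C[C@@H](C)[C@H]1CC[C@H](C)[C@@]12CC=C(C)C(=O)C2
F3 | step 5 | (1S,5S,7aS)-7a-(hydroxymethyl)-1,4-dimethyl-2,3,5,6,7,7a-hexahydro-1H-inden-5-ol | CC1=C2CC[C@H](C)[C@@]2(CO)CC[C@@H]1O
F4 | step 5 | (1S,3aR,4S,5S,7aS)-7a-(hydroxymethyl)-1,4-dimethyloctahydro-1H-inden-5-ol | O[C@@H]1[C@@H](C)[C@H]2CC[C@H](C)[C@@]2(CO)CC1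
F5 | step 5 | (1S,3aR,4S,7aS)-1,4-dimethyl-5-oxooctahydro-1H-indene-7a-carbaldehyde | O=C1[C@@H](C)[C@H]2CC[C@H](C)[C@@]2(C=O)CC1
F6 | step 5 | (1S,3aR,4S,7aS)-1,4-dimethyl-5-oxooctahydro-1H-indene-7a-carboxylic acid | O=C1[C@@H](C)[C@H]2CC[C@H](C)[C@@]2(C(=O)O)CC1
F7 | step 9 | methyl (1S,3aR,4S,7aS)-1,4-dimethyl-5-{[(trifluoromethyl)sulfonyl]oxy}-2,3,3a,4,7,7a-hexahydro-1H-indene-7a-carboxylate | O=S(=O)(OC1=CC[C@]2(C(=O)OC)[C@@H](C)CC[C@@H]2[C@@H]1C)C(F)(F)F
F8 | step 9 | methyl (1S,3aR,4R,7aS)-1,4-dimethyl-2,3,3a,4,7,7a-hexahydro-1H-indene-7a-carboxylate | C1=CC[C@]2(C(=O)OC)[C@@H](C)CC[C@@H]2[C@@H]1C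
F9 | step 9 | methyl (1S,2S,5R)-2-methyl-1-(2-oxoethyl)-5-[(2S)-1-oxopropan-2-yl]cyclopentane-1-carboxylate | O=C[C@@H](C)[C@H]1CC[C@H](C)[C@@]1(C(=O)OC)CC=O
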